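Everything rests on opening the carbocycle of each half (C4a, C5, C6, C7, C8, C8a) at the C4a–C8a bond. The feature exploited is its polyketide pattern: oxygen on C6 and C8, a carboxyl-level C1 on C8a, and the C3/C4 stereodiad attached to C4a. The precursor is therefore a linear methyl 3,5,7-trioxodecanoate. Its terminal ketone (future C4a) bears the anti silyloxy side chain, and chain carbon 6 carries the future C5 methyl. In one operation a mild-base aldol–dehydration forms C4a–C8a, closes the ring and aromatises it to a resorcylate. The derived lactone supplies both unit A (quinone methide) and unit B (isochroman), which a Mannich base joins through C9.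

Key step: step 6

Numbering: isochromene numbering is used for each half (unit A = quinone methide half; unit B = isochroman half, primed; C9 = bridging CH2). "Chain" numbers refer to decanoate 9.
Assumption: unit A and monomer 16 are drawn as the 6-hydroxy-8-oxo tautomer of the target SMILES, which should interconvert freely with the 8-hydroxy-6-oxo form. Compound 9 is handled as a mixture of keto–enol tautomers and chain C6 epimers, all of which converge on aromatisation.

Step 1
Reactants: 1 ethyl (R)-3-hydroxybutanoate; 2 iodomethane
Product: 3 ethyl (2R,3R)-3-hydroxy-2-methylbutanoate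
Conditions: LiN(i-Pr)2 (2.2 equiv), THF, −78 → −20 °C; MeI, DMPU, −78 → 0 °C
Reagents that add atoms: iodomethane (2), CI
Why: Fráter–Seebach alkylation: the rigid lithium-chelated alkoxide enolate should be methylated on the face away from the C3 methyl group, setting the new centre (future C4/C4') anti to the hydroxyl as 2R, while the carbinol centre (future C3/C3') comes unchanged from the chiral pool.

Step 2
Reactants: 3 ethyl (2R,3R)-3-hydroxy-2-methylbutanoate
Product: 4 ethyl (2R,3R)-3-(tert-butyldimethylsilyloxy)-2-methylbutanoate
Conditions: TBSCl, imidazole, DMF, rt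
Reagents that add atoms: tert-butyldimethylsilyl chloride, CC(C)(C)[Si](C)(C)Cl
Why: Standard imidazole-promoted O-silylation of a secondary alcohol; the ether removes the acidic OH before the polyanion chemistry and later keeps O3 from closing onto the polyketone chain.

Step 3
Reactants: 4 ethyl (2R,3R)-3-(tert-butyldimethylsilyloxy)-2-methylbutanoate
Product: 5 (2R,3R)-3-(tert-butyldimethylsilyloxy)-N-methoxy-N,2-dimethylbutanamide
Conditions: MeNH(OMe)·HCl, i-PrMgCl, THF, −20 → 0 °C
Reagents that add atoms: N,O-dimethylhydroxylamine hydrochloride, CNOC.Cl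
Why: Weinreb amide synthesis by direct aminolysis of the ester with the magnesium amide made in the flask; it replaces a saponification/activation sequence, and the low temperature should leave the α-centre untouched.

Step 4
Reactants: 6 methyl acetoacetate; 7 methyl propanoate
Product: 8 methyl 3,5-dioxoheptanoate
Conditions: 6 (2 equiv), NaH then n-BuLi, THF, 0 °C; 7, 0 °C → rt; 1 M aq HCl
Reagents that add atoms: none
Why: Claisen-type γ-acylation of the acetoacetate dianion, which reacts only at its more basic terminal carbon; the dianion is taken in excess because the more acidic product consumes one equivalent of base.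

Step 5
Reactants: 8 methyl 3,5-dioxoheptanoate; 5 (2R,3R)-3-(tert-butyldimethylsilyloxy)-N-methoxy-N,2-dimethylbutanamide
Product: 9 methyl (8R,9R)-9-(tert-butyldimethylsilyloxy)-6,8-dimethyl-3,5,7-trioxodecanoate
Conditions: 8 (1.5 equiv), LiN(i-Pr)2 (4.6 equiv), THF, −78 → 0 °C; 5, −78 → −10 °C; inverse quench into AcOH–THF, −78 °C
Reagents that add atoms: none
Why: Polyanion acylation combined with the Weinreb ketone synthesis: in the 2,4,6-trianion only the last-formed, most basic carbanion (chain C6) attacks the amide, and the chelated tetrahedral adduct lasts until the cold acidic quench, so neither over-addition nor exposure of the epimerisable C4 centre of the new ketone to strong base should occur.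

Step 6
Reactants: 9 methyl (8R,9R)-9-(tert-butyldimethylsilyloxy)-6,8-dimethyl-3,5,7-trioxodecanoate
Product: 11 methyl 2-[(2S,3R)-3-(tert-butyldimethylsilyloxy)butan-2-yl]-4,6-dihydroxy-3-methylbenzoate, via cyclic aldol adduct 10 (not isolated)
Conditions: Cs2CO3 (1.5 equiv), degassed MeOH, 0 °C → rt; then AcOH
Reagents that add atoms: none
Why: Carbonate in methanol reversibly enolises the chain; C8a, the carbon between the ester and the C8 ketone, adds to the C4a ketone to give aldol 10, which loses water by E1cB across C4a–C8a and tautomerises at C6 and C8 to the arene. The closest known reaction type is the biomimetic aldol aromatisation of open-chain 3,5,7-triketo esters to resorcylates under mild base. The one ring formed, the carbocycle C4a–C5–C6–C7–C8–C8a, closes 6-exo-trig at the C4a carbonyl, a mode allowed whether the β-keto ester enolate is counted as enolendo (through C8) or enolexo (through the ester). No lasting stereocenter is made (those of 10 are erased); C3 and C4 are inherited from 3, and C4 should hold because C8a–H, C7–H and C5–H are ionised long before C4–H and because aromatisation turns C4 into a non-acidic benzylic centre. The step needs C- over O-cyclisation and aldol over Claisen closure: the C5 methyl makes the Claisen product a quaternary, non-aromatisable triketone that methoxide reopens, the silyl ether keeps O3 off the C6 carbonyl, and only the aldol channel is drained irreversibly by aromatisation. Methanol matches the methyl ester, so ester exchange is invisible, and the secondary silyl ether tolerates carbonate.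

Step 7
Reactants: 11 methyl 2-[(2S,3R)-3-(tert-butyldimethylsilyloxy)butan-2-yl]-4,6-dihydroxy-3-methylbenzoate
Product: 13 (3R,4S)-6,8-dihydroxy-3,4,5-trimethylisochroman-1-one, via hydroxy ester 12 (not isolated)
Conditions: 2 M aq HCl, THF, 50 °C
Reagents that add atoms: none
Why: Acid-catalysed silyl ether hydrolysis followed by intramolecular transesterification (δ-lactonisation) of the freed O3 onto the adjacent ester; neither the C3–O bond nor the C4–H bond is broken, so both centres should be retained.

Step 8
Reactants: 13 (3R,4S)-6,8-dihydroxy-3,4,5-trimethylisochroman-1-one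
Product: 16 (3R,4S)-6-hydroxy-3,4,5-trimethyl-3,4-dihydroisochromen-8-one (quinone methide monomer), via bis(trimethylsilyl) ether 14 (not isolated), via lactol 15 (not isolated)
Conditions: (Me3Si)2NH, cat. Me3SiCl, MeCN, 60 °C, evaporate; i-Bu2AlH (1.2 equiv), CH2Cl2, −78 °C; 1 M aq HCl, THF, 0 °C → rt
Reagents that add atoms: none
Why: Low-temperature lactone-to-lactol reduction with a dialkylaluminium hydride: transient O-silylation removes the acidic, strongly donating phenoxides that would favour ionisation of the O-aluminated lactol and over-reduction, and dilute acid then strips the aryl silyl ethers and dehydrates lactol 15 to the vinylogous-acid quinone methide without touching C3 or C4.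

Step 9
Reactants: 16 (3R,4S)-6-hydroxy-3,4,5-trimethyl-3,4-dihydroisochromen-8-one (one portion)
Product: 17 (3R,4S)-3,4,5-trimethylisochromane-6,8-diol
Conditions: NaBH4, EtOH, 0 °C
Reagents that add atoms: none
Why: Conjugate hydride addition of borohydride to C1, the electrophilic terminus of the quinone methide, is driven by rearomatisation to the resorcinol; this is the usual way to turn quinone methides of this class into their dihydro compounds.

Step 10
Reactants: 17 (3R,4S)-3,4,5-trimethylisochromane-6,8-diol; 18 N,N-dimethylmethyleneiminium iodide (Eschenmoser's salt)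
Product: 19 (3R,4S)-7-[(dimethylamino)methyl]-3,4,5-trimethylisochromane-6,8-diol
Conditions: CH2=NMe2+ I− (1.05 equiv), MeCN, 0 °C → rt; aq NaHCO3
Reagents that add atoms: N,N-dimethylmethyleneiminium iodide (18), C=[N+](C)C.[I-]
Why: Mannich aminomethylation (electrophilic aromatic substitution): C7' is the only unsubstituted ring position and is activated by both flanking hydroxyls, and the preformed iminium salt avoids free formaldehyde and hence diarylmethane homodimer formation.

Step 11
Reactants: 19 (3R,4S)-7-[(dimethylamino)methyl]-3,4,5-trimethylisochromane-6,8-diol; 16 (3R,4S)-6-hydroxy-3,4,5-trimethyl-3,4-dihydroisochromen-8-one (second portion)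
Product: 21 dicitrinone I, via ortho-quinone methide 20 (not isolated)
Conditions: 16 (1.1 equiv), 1,4-dioxane, 80 °C, N2 sweep; pH 4 buffer wash
Reagents that add atoms: none
Why: Michael addition of an enolised cyclic 1,3-dicarbonyl to an ortho-quinone methide released from a Mannich base, the known way to unsymmetrical methylene-bridged phloroglucinol-type dimers: the vinylogous acid 16 protonates the amine of 19, loss of Me2NH gives 20, and C7 of the enolate of 16 attacks its exocyclic CH2 (C9), while O-alkylation and amine addition at C1 are reversible, C5 is blocked and the enolate form of 16 is not electrophilic.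

Compound list
1 | ethyl (R)-3-hydroxybutanoate | O[C@H](C)CC(=O)OCC | starting material
2 | iodomethane | CI | starting material
3 | ethyl (2R,3R)-3-hydroxy-2-methylbutanoate | CCOC(=O)[C@H](C)[C@@H](C)O | intermediate
4 | ethyl (2R,3R)-3-(tert-butyldimethylsilyloxy)-2-methylbutanoate | CCOC(=O)[C@H](C)[C@@H](C)O[Si](C)(C)C(C)(C)C | intermediate
5 | (2R,3R)-3-(tert-butyldimethylsilyloxy)-N-methoxy-N,2-dimethylbutanamide | CON(C)C(=O)[C@H](C)[C@@H](C)O[Si](C)(C)C(C)(C)C | intermediate
6 | methyl acetoacetate | COC(=O)CC(C)=O | starting material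
7 | methyl propanoate | CCC(=O)OC | starting material
8 | methyl 3,5-dioxoheptanoate | CCC(=O)CC(=O)CC(=O)OC | intermediate
9 | methyl (8R,9R)-9-(tert-butyldimethylsilyloxy)-6,8-dimethyl-3,5,7-trioxodecanoate (chain C6 epimers, keto–enol mixture) | COC(=O)CC(=O)CC(=O)C(C)C(=O)[C@H](C)[C@@H](C)O[Si](C)(C)C(C)(C)C | intermediate
10 | methyl 2-[(2R,3R)-3-(tert-butyldimethylsilyloxy)butan-2-yl]-2-hydroxy-3-methyl-4,6-dioxocyclohexane-1-carboxylate (ring centres undefined) | COC(=O)C1C(=O)CC(=O)C(C)C1(O)[C@H](C)[C@@H](C)O[Si](C)(C)C(C)(C)C | intermediate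
11 | methyl 2-[(2S,3R)-3-(tert-butyldimethylsilyloxy)butan-2-yl]-4,6-dihydroxy-3-methylbenzoate | COC(=O)c1c(O)cc(O)c(C)c1[C@H](C)[C@@H](C)O[Si](C)(C)C(C)(C)C | intermediate
12 | methyl 4,6-dihydroxy-2-[(2S,3R)-3-hydroxybutan-2-yl]-3-methylbenzoate | COC(=O)c1c(O)cc(O)c(C)c1[C@H](C)[C@@H](C)O | intermediate
13 | (3R,4S)-6,8-dihydroxy-3,4,5-trimethylisochroman-1-one | Cc1c(O)cc(O)c2c1[C@H](C)[C@@H](C)OC2=O | intermediate
14 | (3R,4S)-3,4,5-trimethyl-6,8-bis(trimethylsilyloxy)isochroman-1-one | Cc1c(O[Si](C)(C)C)cc(O[Si](C)(C)C)c2c1[C@H](C)[C@@H](C)OC2=O | intermediate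
15 | (3R,4S)-3,4,5-trimethylisochromane-1,6,8-triol (C1 epimers) | Cc1c(O)cc(O)c2c1[C@H](C)[C@@H](C)OC2O | intermediate
16 | (3R,4S)-6-hydroxy-3,4,5-trimethyl-3,4-dihydroisochromen-8-one | CC1=C2C(=CO[C@H](C)[C@H]2C)C(=O)C=C1O | intermediate
17 | (3R,4S)-3,4,5-trimethylisochromane-6,8-diol | Cc1c(O)cc(O)c2c1[C@H](C)[C@@H](C)OC2 | intermediate
18 | N,N-dimethylmethyleneiminium iodide | C=[N+](C)C.[I-] | starting material
19 | (3R,4S)-7-[(dimethylamino)methyl]-3,4,5-trimethylisochromane-6,8-diol | Cc1c(O)c(CN(C)C)c(O)c2c1[C@H](C)[C@@H](C)OC2 | intermediate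
20 | (3R,4S)-8-hydroxy-3,4,5-trimethyl-7-methylidene-3,4-dihydro-1H-isochromen-6(7H)-one | C=C1C(=O)C(C)=C2[C@H](C)[C@@H](C)OCC2=C1O | intermediate
21 | dicitrinone I: (3R,4S)-7-{[(3R,4S)-6,8-dihydroxy-3,4,5-trimethylisochroman-7-yl]methyl}-6-hydroxy-3,4,5-trimethyl-3,4-dihydroisochromen-8-one | CC1=C2C(=CO[C@H](C)[C@H]2C)C(=O)C(Cc2c(O)c(C)c3c(c2O)CO[C@H](C)[C@H]3C)=C1O | target

Total step count: 11.
Longest linear sequence: 10 steps (1, 2, 3, 5, 6, 7, 8, 9, 10, 11) from 1; step 4 is the side branch.

Steps most likely to fail

1. Step 6. The C4a carbonyl sits between two branched carbons, so C–C closure may be slow. Several processes could then take over: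
- O-cyclisation of the C6 enol onto the ester
- methoxide-induced chain cleavage beside the C5 methyl
- β-elimination of the silyloxy group
- erosion at C4

Fallback, setting out from 5 and coming back at 13: the ester is masked as a dioxinone. This removes both ester-based side reactions, fixes the C8=C8a geometry and lets the closure run with an amine base in an aprotic solvent. Commercial 2,2,6-trimethyl-4H-1,3-dioxin-4-one is deprotonated with LiN(i-Pr)2 and acylated at its methyl carbon with propanoyl chloride to give keto-dioxinone F1. The dianion of F1 (two equivalents of LiN(i-Pr)2) is acylated by 5 to give diketo-dioxinone F2. Et3N in CH2Cl2 should aromatise F2 to benzodioxinone F3. Aqueous HCl in THF then cleaves the silyl ether to hydroxy benzodioxinone F4, whose O3 opens the dioxinone carbonyl with loss of acetone to give 13.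

2. Step 11. Unit A is both a nucleophile (C7) and an electrophile (C1). Three processes may erode the cross-coupling:
- self-condensation from C7 to C1
- lasting capture of the liberated amine or of water at C1
- retro-Mannich scrambling of 19 toward a symmetrical unit B dimer

Fallback, setting out from 19 and 13 and coming back at 21: the bridge is built before any quinone methide of unit A exists. Heating 19 in 1,4-dioxane with lactone 13, a robust resorcinol whose only free ring position is C7, should give lactone–isochroman dimer F5 by the same methide capture. The four phenols are masked with (Me3Si)2NH as tetrakis(trimethylsilyl) ether F6, and the single lactone is reduced with i-Bu2AlH at −78 °C. Dilute HCl then liberates lactol F7, which dehydrates to 21 in the manner of step 8.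

3. Step 5. Attack of a secondary carbanion on an α-branched amide may be slower than proton transfer from the amide α-position or base-induced breakdown of the N-methoxy group. Material would then be returned or degraded.

Fallback, setting out from 5 and 8 and coming back at 9: acylation is replaced by aldol addition plus oxidation. Amide 5 is reduced with i-Bu2AlH (THF, −78 °C) to aldehyde F8. The trianion of 8 adds to this far more reactive electrophile at −78 °C to give hydroxy diketo ester F9 as a mixture of carbinol epimers. 2-Iodoxybenzoic acid in EtOAc then oxidises the β-hydroxy ketone to the β-diketone 9.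

Further compounds
F1 | step 6 | 2,2-dimethyl-6-(2-oxobutyl)-4H-1,3-dioxin-4-one | CCC(=O)CC1=CC(=O)OC(C)(C)O1
F2 | step 6 | 6-[(5R,6R)-6-(tert-butyldimethylsilyloxy)-3,5-dimethyl-2,4-dioxoheptyl]-2,2-dimethyl-4H-1,3-dioxin-4-one | CC1(C)OC(=O)C=C(CC(=O)C(C)C(=O)[C@H](C)[C@@H](C)O[Si](C)(C)C(C)(C)C)O1
F3 | step 6 | 5-[(2S,3R)-3-(tert-butyldimethylsilyloxy)butan-2-yl]-7-hydroxy-2,2,6-trimethyl-4H-1,3-benzodioxin-4-one | CC1(C)OC(=O)c2c(O1)cc(O)c(C)c2[C@H](C)[C@@H](C)O[Si](C)(C)C(C)(C)C
F4 | step 6 | 7-hydroxy-5-[(2S,3R)-3-hydroxybutan-2-yl]-2,2,6-trimethyl-4H-1,3-benzodioxin-4-one | CC1(C)OC(=O)c2c(O1)cc(O)c(C)c2[C@H](C)[C@@H](C)O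
F5 | step 11 | (3R,4S)-7-{[(3R,4S)-6,8-dihydroxy-3,4,5-trimethylisochroman-7-yl]methyl}-6,8-dihydroxy-3,4,5-trimethylisochroman-1-one | Cc1c(O)c(Cc3c(O)c(C)c4c(c3O)CO[C@H](C)[C@H]4C)c(O)c2c1[C@H](C)[C@@H](C)OC2=O
F6 | step 11 | tetrakis(trimethylsilyl) ether of F5 | Cc1c(O[Si](C)(C)C)c(Cc3c(O[Si](C)(C)C)c(C)c4c(c3O[Si](C)(C)C)CO[C@H](C)[C@H]4C)c(O[Si](C)(C)C)c2c1[C@H](C)[C@@H](C)OC2=O
F7 | step 11 | (3R,4S)-7-{[(3R,4S)-6,8-dihydroxy-3,4,5-trimethylisochroman-7-yl]methyl}-3,4,5-trimethylisochromane-1,6,8-triol (C1 epimers) | Cc1c(O)c(Cc3c(O)c(C)c4c(c3O)CO[C@H](C)[C@H]4C)c(O)c2c1[C@H](C)[C@@H](C)OC2O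
F8 | step 5 | (2R,3R)-3-(tert-butyldimethylsilyloxy)-2-methylbutanal | O=C[C@H](C)[C@@H](C)O[Si](C)(C)C(C)(C)C
F9 | step 5 | methyl (8S,9R)-9-(tert-butyldimethylsilyloxy)-7-hydroxy-6,8-dimethyl-3,5-dioxodecanoate (C6 and C7 undefined) | COC(=O)CC(=O)CC(=O)C(C)C(O)[C@H](C)[C@@H](C)O[Si](C)(C)C(C)(C)C
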